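**Plan**

1. Numbering (drimane): ring A = C1–C5 + C10, ring B = C5–C10, C11 = the OCH2 carbon, C12 = the exocyclic CH2; "α" is the face anti to the angular C10 methyl, "β" the face syn to it.
2. Retrosynthetic cuts, in order: the O–C11 aryl ether; C9–C11 together with the C8=C12 double bond (formaldehyde ene); the C2–O bond; C3–C4 (ring A); C10–C1 and C5–C4 (conjugate addition and Michael trapping on 2-methylcyclohex-2-enone).
3. Forward order: ring B is the starting cyclohexenone and receives an isopropenyl arm at C5 and a 2-cyanoethyl arm at C10; ring A is the only ring closed in the route, through C3–C4; the coumarin is attached ready-made (isofraxidin) in the last step.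
4. Enabling feature: the C3 carbonyl of ring A lies between the quaternary gem-dimethyl carbon C4 and the C2–C1 chain. C4 can therefore be a tertiary radical (isopropenyl group + H•, its CH2 becoming the second geminal methyl) and C3 the carbon of a nitrile that this radical attacks and that hydrolysis turns into the ketone.
5. Stereochemistry: C5 by ligand-controlled asymmetric conjugate addition; C10 by anti Michael trapping of the enolate, which fixes the trans ring fusion before ring A exists; C2 by α-epoxidation of the C2=C3 enol acetate and thermal acetoxy shift with inversion; C9 by α-face ene attack.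
6. Helper: a C8=C9 enol triflate hides the ring-B alkene from the hydrogen-atom transfer and from the epoxidation, and is reduced to the alkene just before the ene reaction.

Key step: step 4

Remark: in step 1 the enantiomer of the ligand is taken that gives the (R)-configured isopropenyl-bearing carbon; every later stereocentre is derived from this one.

**Step 1**
Reactants: 1 2-methylcyclohex-2-en-1-one; 2 isopropenylmagnesium bromide; 3 acrylonitrile
Product: 5 3-[(1R,6R)-1-methyl-2-oxo-6-(prop-1-en-2-yl)cyclohexyl]propanenitrile, via bromomagnesium enolate 4 (not isolated)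
Conditions: Cu(OTf)2 (3 mol %), 1-(2,4,6-trimethylphenyl)-3-[(2S)-1-hydroxy-4-methylpentan-2-yl]-4,5-dihydroimidazolium hexafluorophosphate or its enantiomer (NHC precursor, 4 mol %), Et2O, −30 °C; then CH2=CHCN, −30 to 0 °C; aq. NH4Cl
Reagents that add atoms: none
Why: Copper-catalysed asymmetric conjugate addition of the alkenyl Grignard reagent should set C5 under ligand control, and the regiodefined tetrasubstituted enolate 4 should then add to acrylonitrile (Michael reaction) on the face anti to the new isopropenyl group, which makes quaternary C10 with the cyanoethyl arm trans to the isopropenyl arm.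

**Step 2**
Reactants: 5
Product: 6 3-[(1R,3RS,6R)-1,3-dimethyl-2-oxo-6-(prop-1-en-2-yl)cyclohexyl]propanenitrile (both epimers at the new methyl-bearing carbon)
Conditions: LiN(iPr)2 (1.05 equiv), THF, −78 °C; MeI, −78 to 0 °C
Reagents that add atoms: iodomethane, CI
Why: Enolate alkylation: the ketone can enolise only toward C8 (C10 is quaternary) and its α-CH2 is far more acidic than the CH2 next to the nitrile, and the configuration of the new centre does not matter because it becomes trigonal in step 3.

**Step 3**
Reactants: 6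
Product: 7 (5R,6R)-6-(2-cyanoethyl)-2,6-dimethyl-5-(prop-1-en-2-yl)cyclohex-1-en-1-yl trifluoromethanesulfonate
Conditions: KN(SiMe3)2, THF, −78 to −20 °C; PhNTf2, −78 °C to rt
Reagents that add atoms: N-phenylbis(trifluoromethanesulfonimide), O=S(=O)(N(c1ccccc1)S(=O)(=O)C(F)(F)F)C(F)(F)F
Why: Enol triflate formation from the only enolate the ketone can form gives a tetrasubstituted, electron-poor C8=C9 double bond that the reagents of steps 4–6 should not attack and that step 7 turns into the alkene needed for step 8.

**Step 4**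
Reactants: 7
Product: 9 (4aS,8aR)-2,5,5,8a-tetramethyl-6-oxo-3,4,4a,5,6,7,8,8a-octahydronaphthalen-1-yl trifluoromethanesulfonate, via ketimine 8 (not isolated)
Conditions: Fe(acac)3 (0.5 equiv), PhSiH3 (2.5 equiv), EtOH, 60 °C, under argon; then 1 M HCl, THF, rt
Reagents that add atoms: water, O
Why: An Fe–H species formed from Fe(acac)3 and PhSiH3 in ethanol should transfer a hydrogen atom to the CH2 terminus of the isopropenyl group (Markovnikov sense), which makes C4 a tertiary radical and the former CH2 the second geminal methyl; this nucleophilic radical adds to the nitrile carbon C3, and the iminyl radical is reduced and protonated to ketimine 8, which the acidic work-up hydrolyses to the C3 ketone. The closest known reaction type is the metal-hydride hydrogen-atom-transfer (MHAT) cyclisation of alkene-tethered nitriles to cyclic ketones, the hydride-initiated relative of tin-mediated radical cyclisations onto nitriles. Ring A is closed through the C3–C4 bond in the 6-exo-dig mode. No stereocentre is created (C4 becomes a CMe2 carbon, C3 is trigonal), and the trans ring fusion cannot be lost because C5 and C10 were set in step 1 and hold the two reacting arms trans-diequatorial. The step needs chemoselective hydrogen-atom transfer to the isopropenyl group, which the substrate secures because its only other C=C is the tetrasubstituted, electron-poor enol triflate, and it needs ring closure to outrun reduction of the radical, which the pre-organised six-membered transition state with a fully substituted radical centre should favour.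

**Step 5**
Reactants: 9
Product: 10 (4aR,8aR)-2,5,5,8a-tetramethyl-1-(trifluoromethanesulfonyloxy)-3,4,4a,5,8,8a-hexahydronaphthalen-6-yl acetate (the C2=C3 enol acetate of 9)
Conditions: isopropenyl acetate (solvent), TsOH·H2O (5 mol %), reflux with slow distillation of acetone
Reagents that add atoms: isopropenyl acetate, CC(=C)OC(C)=O
Why: Acid-catalysed enol ester exchange; only C2 carries α-hydrogens (C4 is quaternary), so a single enol acetate can form.

**Step 6**
Reactants: 10
Product: 12 (2R,4aS,8aR)-4,4,7,8a-tetramethyl-3-oxo-8-(trifluoromethanesulfonyloxy)-1,2,3,4,4a,5,6,8a-octahydronaphthalen-2-yl acetate, via epoxy acetate 11 (not isolated)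
Conditions: dimethyldioxirane, acetone, 0 °C; evaporate; toluene, 110 °C, base-washed glassware
Reagents that add atoms: dimethyldioxirane, CC1(C)OO1
Why: Epoxidation of the electron-rich enol acetate should occur on the α-face (anti to the axial C10 and C4 methyls, the enol triflate being too electron-poor to react), and the thermal enol ester epoxide rearrangement then moves the acetoxy group intramolecularly from C3 to C2 with inversion, which places the acetate on the β-face (axial, syn to the angular methyl) and restores the C3 ketone.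

**Step 7**
Reactants: 12
Product: 13 (2R,4aS,8aS)-4,4,7,8a-tetramethyl-3-oxo-1,2,3,4,4a,5,6,8a-octahydronaphthalen-2-yl acetate
Conditions: Pd(PPh3)4 (5 mol %), LiCl (3 equiv), Bu3SnH (1.3 equiv), THF, 60 °C
Reagents that add atoms: none
Why: Palladium-catalysed reduction of the vinyl triflate (oxidative addition to zerovalent palladium, hydride transfer from tin, reductive elimination) runs under neutral conditions that should leave the epimerisable axial acetate untouched and unveils the trisubstituted C8=C9 alkene.

**Step 8**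
Reactants: 13
Product: 14 (2R,4aS,8S,8aR)-8-(hydroxymethyl)-4,4,8a-trimethyl-7-methylidene-3-oxodecahydronaphthalen-2-yl acetate
Conditions: paraformaldehyde (3 equiv), Me2AlCl (3 equiv, hexanes), CH2Cl2, −78 to 0 °C
Reagents that add atoms: formaldehyde (from paraformaldehyde), C=O
Why: Lewis-acid-promoted carbonyl-ene reaction: the formaldehyde–Me2AlCl complex should bond to the less substituted alkene carbon C9 on the α-face, anti to the axial angular methyl, and take its hydrogen from the C8 methyl group (the allylic group cis to the vinylic hydrogen), which gives the axial CH2OH at C9 and the exocyclic C8=C12 double bond in one operation.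

**Step 9**
Reactants: 14; 15 isofraxidin (7-hydroxy-6,8-dimethoxy-2H-chromen-2-one)
Product: 16 (2R,4aS,8S,8aR)-8-{[(6,8-dimethoxy-2-oxo-2H-chromen-7-yl)oxy]methyl}-4,4,8a-trimethyl-7-methylidene-3-oxodecahydronaphthalen-2-yl acetate (CNP0183157.1)
Conditions: PPh3, diisopropyl azodicarboxylate, THF, 0 °C to rt
Reagents that add atoms: none
Why: Mitsunobu etherification of the primary alcohol with the acidic 7-hydroxycoumarin touches no stereocentre, and its near-neutral medium should spare the axial acetate, the exocyclic alkene and the lactone.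

**Compound list**

1 | 2-methylcyclohex-2-en-1-one | CC1=CCCCC1=O | starting material
2 | isopropenylmagnesium bromide (prop-1-en-2-ylmagnesium bromide) | CC(=C)[Mg]Br | starting material
3 | acrylonitrile | C=CC#N | starting material
4 | bromomagnesium (3R)-2-methyl-3-(prop-1-en-2-yl)cyclohex-1-en-1-olate | Br[Mg]OC1=C(C)[C@@H](C(C)=C)CCC1 | intermediate
5 | 3-[(1R,6R)-1-methyl-2-oxo-6-(prop-1-en-2-yl)cyclohexyl]propanenitrile | O=C1CCC[C@H](C(C)=C)[C@@]1(C)CCC#N | intermediate
6 | 3-[(1R,3RS,6R)-1,3-dimethyl-2-oxo-6-(prop-1-en-2-yl)cyclohexyl]propanenitrile | O=C1C(C)CC[C@H](C(C)=C)[C@@]1(C)CCC#N | intermediate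
7 | (5R,6R)-6-(2-cyanoethyl)-2,6-dimethyl-5-(prop-1-en-2-yl)cyclohex-1-en-1-yl trifluoromethanesulfonate | FC(F)(F)S(=O)(=O)OC1=C(C)CC[C@H](C(C)=C)[C@@]1(C)CCC#N | intermediate
8 | (4aR,8aR)-6-imino-2,5,5,8a-tetramethyl-3,4,4a,5,6,7,8,8a-octahydronaphthalen-1-yl trifluoromethanesulfonate (N–H ketimine of 9) | CC1=C(OS(=O)(=O)C(F)(F)F)[C@]2(C)CCC(=N)C(C)(C)[C@H]2CC1 | intermediate
9 | (4aS,8aR)-2,5,5,8a-tetramethyl-6-oxo-3,4,4a,5,6,7,8,8a-octahydronaphthalen-1-yl trifluoromethanesulfonate (trans-fused) | CC1=C(OS(=O)(=O)C(F)(F)F)[C@]2(C)CCC(=O)C(C)(C)[C@H]2CC1 | intermediate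
10 | (4aR,8aR)-2,5,5,8a-tetramethyl-1-(trifluoromethanesulfonyloxy)-3,4,4a,5,8,8a-hexahydronaphthalen-6-yl acetate | CC1=C(OS(=O)(=O)C(F)(F)F)[C@]2(C)CC=C(OC(C)=O)C(C)(C)[C@H]2CC1 | intermediate
11 | 2α,3α-epoxide of 10 (oxirane oxygen anti to the angular methyl, 3-acetoxy group syn to it) | CC1=C(OS(=O)(=O)C(F)(F)F)[C@]2(C)C[C@@H]3O[C@]3(OC(C)=O)C(C)(C)[C@H]2CC1 | intermediate
12 | (2R,4aS,8aR)-4,4,7,8a-tetramethyl-3-oxo-8-(trifluoromethanesulfonyloxy)-1,2,3,4,4a,5,6,8a-octahydronaphthalen-2-yl acetate (acetate axial, syn to the angular methyl) | CC1=C(OS(=O)(=O)C(F)(F)F)[C@]2(C)C[C@@H](OC(C)=O)C(=O)C(C)(C)[C@H]2CC1 | intermediate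
13 | (2R,4aS,8aS)-4,4,7,8a-tetramethyl-3-oxo-1,2,3,4,4a,5,6,8a-octahydronaphthalen-2-yl acetate | CC1=C[C@]2(C)C[C@@H](OC(C)=O)C(=O)C(C)(C)[C@H]2CC1 | intermediate
14 | (2R,4aS,8S,8aR)-8-(hydroxymethyl)-4,4,8a-trimethyl-7-methylidene-3-oxodecahydronaphthalen-2-yl acetate | C=C1CC[C@@H]2C(C)(C)C(=O)[C@H](OC(C)=O)C[C@@]2(C)[C@H]1CO | intermediate
15 | isofraxidin (7-hydroxy-6,8-dimethoxy-2H-chromen-2-one) | COc1cc2ccc(=O)oc2c(OC)c1O | starting material
16 | (2R,4aS,8S,8aR)-8-{[(6,8-dimethoxy-2-oxo-2H-chromen-7-yl)oxy]methyl}-4,4,8a-trimethyl-7-methylidene-3-oxodecahydronaphthalen-2-yl acetate | C=C1CC[C@@H]2C(C)(C)C(=O)[C@H](OC(C)=O)C[C@@]2(C)[C@H]1COc1c(OC)cc2ccc(=O)oc2c1OC | target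

**Step count and risks**

Total steps: 9. Longest linear sequence: 9 steps (1 to 16).

The three steps most likely to fail:

Step 4. The tertiary C4 radical may be quenched before it adds to the weakly radical-accepting nitrile, either by reduction with the excess hydride source or by a 1,5-hydrogen shift from C2–H. Fallback: from 7, Markovnikov hydrobromination of the isopropenyl group (HBr in AcOH, 0 °C) should give (5S,6R)-5-(2-bromopropan-2-yl)-6-(2-cyanoethyl)-2,6-dimethylcyclohex-1-en-1-yl trifluoromethanesulfonate F1. Slow addition of Bu3SnH with AIBN in refluxing benzene then generates the same radical by bromine abstraction in a chain whose hydrogen-donor concentration can be kept low (the classical tin-mediated radical cyclisation onto a nitrile). Hydrolysis of ketimine 8 (1 M HCl) returns to the route at 9.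

Step 6. The acetoxy group may fail to reach the β-face of C2, which is flanked by two axial methyls, so that the ionic pathway with retention takes over and the equatorial acetate forms. Fallback: from 10, epoxidise as before and let epoxy acetate 11 rearrange under acid catalysis (silica gel or 1 mol % TsOH, CH2Cl2). Acyl transfer to the oxirane oxygen, with retention at C2, should give the equatorial epimer (2S,4aS,8aR)-4,4,7,8a-tetramethyl-3-oxo-8-(trifluoromethanesulfonyloxy)-1,2,3,4,4a,5,6,8a-octahydronaphthalen-2-yl acetate F2. Deprotonation at C2 (LiN(SiMe3)2, THF, −78 °C) and kinetic protonation of the enolate on the unhindered α-face (2,6-di-tert-butylphenol, −78 °C) returns to the route at 12.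

Step 8. The ene reaction may lose its proton toward C7 (endocyclic alkene) instead of from the C8 methyl, or the aluminium Lewis acid may damage the α-acetoxy ketone. Fallback (silicon-directed SE2′ substitution in place of the ene hydrogen shift), setting out from 5 and returning at 14:
- Alkylate the enolate of 5 with (trimethylsilyl)methyl trifluoromethanesulfonate instead of MeI to give 3-[(1R,3RS,6R)-1-methyl-2-oxo-6-(prop-1-en-2-yl)-3-[(trimethylsilyl)methyl]cyclohexyl]propanenitrile F3.
- Carry F3 through the operations of steps 3–7, forming the enol acetate with KN(SiMe3)2 and Ac2O to avoid protodesilylation.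
- This gives in turn (5R,6R)-6-(2-cyanoethyl)-6-methyl-5-(prop-1-en-2-yl)-2-[(trimethylsilyl)methyl]cyclohex-1-en-1-yl trifluoromethanesulfonate F4; the 6-imino analogue of F6 (ketimine, not isolated) F5; (4aS,8aR)-5,5,8a-trimethyl-6-oxo-2-[(trimethylsilyl)methyl]-3,4,4a,5,6,7,8,8a-octahydronaphthalen-1-yl trifluoromethanesulfonate F6; its C2=C3 enol acetate, (4aR,8aR)-5,5,8a-trimethyl-1-(trifluoromethanesulfonyloxy)-2-[(trimethylsilyl)methyl]-3,4,4a,5,8,8a-hexahydronaphthalen-6-yl acetate F7; the 2α,3α-epoxide of F7 (not isolated) F8; (2R,4aS,8aR)-4,4,8a-trimethyl-3-oxo-8-(trifluoromethanesulfonyloxy)-7-[(trimethylsilyl)methyl]-1,2,3,4,4a,5,6,8a-octahydronaphthalen-2-yl acetate F9; and, after triflate reduction, the allylsilane (2R,4aS,8aS)-4,4,8a-trimethyl-3-oxo-7-[(trimethylsilyl)methyl]-1,2,3,4,4a,5,6,8a-octahydronaphthalen-2-yl acetate F10.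
- Hosomi–Sakurai hydroxymethylation of F10 (1,3,5-trioxane, BF3·OEt2, CH2Cl2, −78 °C) can place the new double bond only at C8=C12 and, with α-face attack at C9, gives 14.

**Further compounds**

F1 | step 4 | (5S,6R)-5-(2-bromopropan-2-yl)-6-(2-cyanoethyl)-2,6-dimethylcyclohex-1-en-1-yl trifluoromethanesulfonate | FC(F)(F)S(=O)(=O)OC1=C(C)CC[C@H](C(C)(C)Br)[C@@]1(C)CCC#N
F2 | step 6 | (2S,4aS,8aR)-4,4,7,8a-tetramethyl-3-oxo-8-(trifluoromethanesulfonyloxy)-1,2,3,4,4a,5,6,8a-octahydronaphthalen-2-yl acetate | CC1=C(OS(=O)(=O)C(F)(F)F)[C@]2(C)C[C@H](OC(C)=O)C(=O)C(C)(C)[C@H]2CC1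
F3 | step 8 | 3-[(1R,3RS,6R)-1-methyl-2-oxo-6-(prop-1-en-2-yl)-3-[(trimethylsilyl)methyl]cyclohexyl]propanenitrile | O=C1C(C[Si](C)(C)C)CC[C@H](C(C)=C)[C@@]1(C)CCC#N
F4 | step 8 | (5R,6R)-6-(2-cyanoethyl)-6-methyl-5-(prop-1-en-2-yl)-2-[(trimethylsilyl)methyl]cyclohex-1-en-1-yl trifluoromethanesulfonate | FC(F)(F)S(=O)(=O)OC1=C(C[Si](C)(C)C)CC[C@H](C(C)=C)[C@@]1(C)CCC#N
F5 | step 8 | 6-imino analogue (N–H ketimine) of F6 | C[Si](C)(C)CC1=C(OS(=O)(=O)C(F)(F)F)[C@]2(C)CCC(=N)C(C)(C)[C@H]2CC1
F6 | step 8 | (4aS,8aR)-5,5,8a-trimethyl-6-oxo-2-[(trimethylsilyl)methyl]-3,4,4a,5,6,7,8,8a-octahydronaphthalen-1-yl trifluoromethanesulfonate | C[Si](C)(C)CC1=C(OS(=O)(=O)C(F)(F)F)[C@]2(C)CCC(=O)C(C)(C)[C@H]2CC1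
F7 | step 8 | (4aR,8aR)-5,5,8a-trimethyl-1-(trifluoromethanesulfonyloxy)-2-[(trimethylsilyl)methyl]-3,4,4a,5,8,8a-hexahydronaphthalen-6-yl acetate | C[Si](C)(C)CC1=C(OS(=O)(=O)C(F)(F)F)[C@]2(C)CC=C(OC(C)=O)C(C)(C)[C@H]2CC1
F8 | step 8 | 2α,3α-epoxide of F7 (oxirane oxygen anti to the angular methyl) | C[Si](C)(C)CC1=C(OS(=O)(=O)C(F)(F)F)[C@]2(C)C[C@@H]3O[C@]3(OC(C)=O)C(C)(C)[C@H]2CC1
F9 | step 8 | (2R,4aS,8aR)-4,4,8a-trimethyl-3-oxo-8-(trifluoromethanesulfonyloxy)-7-[(trimethylsilyl)methyl]-1,2,3,4,4a,5,6,8a-octahydronaphthalen-2-yl acetate | C[Si](C)(C)CC1=C(OS(=O)(=O)C(F)(F)F)[C@]2(C)C[C@@H](OC(C)=O)C(=O)C(C)(C)[C@H]2CC1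
F10 | step 8 | (2R,4aS,8aS)-4,4,8a-trimethyl-3-oxo-7-[(trimethylsilyl)methyl]-1,2,3,4,4a,5,6,8a-octahydronaphthalen-2-yl acetate | C[Si](C)(C)CC1=C[C@]2(C)C[C@@H](OC(C)=O)C(=O)C(C)(C)[C@H]2CC1
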